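**Retrosynthetic overview** (lactone numbering: O1, C2 carbonyl, C3 methoxy, C4 aryl, C5 quaternary)
1. The target comes from its TBS/dibenzyl-protected form by desilylation and hydrogenolysis.
2. The butenolide ring is made last: O1–C2 by acylating a tertiary α-hydroxy β-keto ester with methoxyacetyl chloride, then C3=C4 by intramolecular aldol condensation.
3. The key C4–C5 bond and the quaternary centre come from an intermolecular aldol of a Seebach dioxolanone lithium enolate (chroman half) with 3,4-bis(benzyloxy)benzaldehyde, followed by methanolysis and oxidation.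
4. The chroman-bearing dioxolanone comes from D-tyrosine: diazotisation with retention, pivalaldehyde acetal, then propargyl ether Claisen to the chromene, Jacobsen epoxidation and benzylic hydrogenolysis.
5. Ring order: dioxolanone (temporary auxiliary ring), then chromene/chroman, then butenolide.

Assumption: D-tyrosine counts as a cheap commercial starting material, and the (R,R)-salen manganese catalyst is taken to give the (3R,4R)-epoxide as with other 2,2-dimethylchromenes (otherwise its enantiomer is used).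

**Step 1**
Reactants: 1 D-tyrosine
Product: 3 (R)-2-hydroxy-3-(4-hydroxyphenyl)propanoic acid, via α-lactone 2 (not isolated)
Conditions: NaNO2, 1 M aq. H2SO4, 0 °C to rt
Reagents that add atoms: water (O)
Why: Diazotisation of the α-amino acid goes with net retention because the neighbouring carboxylate displaces N2 to give α-lactone 2, which water reopens (double inversion), so the (R) centre of D-tyrosine is carried into 3.

**Step 2**
Reactants: 3 (R)-2-hydroxy-3-(4-hydroxyphenyl)propanoic acid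
Product: 4 (2R,5R)-2-tert-butyl-5-(4-hydroxybenzyl)-1,3-dioxolan-4-one (cis)
Conditions: t-BuCHO, TsOH·H2O (cat.), H2SO4 (cat.), pentane, reflux, Dean–Stark; cis isomer recrystallised
Reagents that add atoms: pivalaldehyde (CC(C)(C)C=O)
Why: Acid-catalysed acetalisation (Seebach dioxolanone formation) gives mainly the cis ring, so the new acetal centre is set (2R) by 1,3-induction from C5 and the minor trans isomer is removed by crystallisation, while the phenol forms no stable acetal.

**Step 3**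
Reactants: 4 (2R,5R)-2-tert-butyl-5-(4-hydroxybenzyl)-1,3-dioxolan-4-one; 5 3-chloro-3-methylbut-1-yne
Product: 6 (2R,5R)-2-tert-butyl-5-{4-[(2-methylbut-3-yn-2-yl)oxy]benzyl}-1,3-dioxolan-4-one
Conditions: DBU, CuCl2·2H2O (1 mol %), MeCN, 0 °C
Reagents that add atoms: none
Why: Copper-catalysed O-propargylation (nucleophilic substitution by the phenoxide, the only acidic OH) gives the aryl 1,1-dimethylpropargyl ether under conditions too mild to open the dioxolanone.

**Step 4**
Reactants: 6 (2R,5R)-2-tert-butyl-5-{4-[(2-methylbut-3-yn-2-yl)oxy]benzyl}-1,3-dioxolan-4-one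
Product: 8 (2R,5R)-2-tert-butyl-5-[(2,2-dimethyl-2H-chromen-6-yl)methyl]-1,3-dioxolan-4-one, via o-allenylphenol 7 (not isolated)
Conditions: o-xylene, 145 °C
Reagents that add atoms: none
Why: A thermal aromatic propargyl Claisen rearrangement gives allenylphenol 7, which closes by 1,5-hydrogen shift and oxa-6π-electrocyclisation to the 2,2-dimethylchromene, and the two ortho positions are equivalent so only one regioisomer can form.

**Step 5**
Reactants: 8 (2R,5R)-2-tert-butyl-5-[(2,2-dimethyl-2H-chromen-6-yl)methyl]-1,3-dioxolan-4-one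
Product: 9 (2R,5R)-2-tert-butyl-5-{[(3R,4R)-3,4-epoxy-2,2-dimethylchroman-6-yl]methyl}-1,3-dioxolan-4-one
Conditions: (R,R)-Jacobsen catalyst, [(R,R)-N,N'-bis(3,5-di-tert-butylsalicylidene)-1,2-cyclohexanediaminato]MnCl (trivalent manganese, 5 mol %), mCPBA, NMO, CH2Cl2, −78 °C
Reagents that add atoms: mCPBA (O=C(OO)c1cccc(Cl)c1)
Why: Jacobsen–Katsuki epoxidation, for which 2,2-dimethylchromenes are the best substrate class, sets chroman C3 and C4 as (3R,4R) under catalyst control, the remote dioxolanone centres having no influence.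

**Step 6**
Reactants: 9 (2R,5R)-2-tert-butyl-5-{[(3R,4R)-3,4-epoxy-2,2-dimethylchroman-6-yl]methyl}-1,3-dioxolan-4-one
Product: 10 (2R,5R)-2-tert-butyl-5-{[(3R)-3-hydroxy-2,2-dimethylchroman-6-yl]methyl}-1,3-dioxolan-4-one
Conditions: H2 (1 atm), Pd/C (10 %), EtOAc, rt
Reagents that add atoms: none
Why: Catalytic hydrogenolysis cleaves only the benzylic C4–O bond of the aryl epoxide, so the C3–O bond and the (3R) carbinol centre stay untouched.

**Step 7**
Reactants: 10 (2R,5R)-2-tert-butyl-5-{[(3R)-3-hydroxy-2,2-dimethylchroman-6-yl]methyl}-1,3-dioxolan-4-one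
Product: 11 (2R,5R)-2-tert-butyl-5-{[(3R)-3-(tert-butyldimethylsilyloxy)-2,2-dimethylchroman-6-yl]methyl}-1,3-dioxolan-4-one
Conditions: TBSOTf, 2,6-lutidine, CH2Cl2, 0 °C
Reagents that add atoms: TBSOTf (CC(C)(C)[Si](C)(C)OS(=O)(=O)C(F)(F)F)
Why: Silylation with the silyl triflate protects the hindered secondary alcohol as a base-stable silyl ether, so only the dioxolanone is deprotonated in the next step.

**Step 8**
Reactants: 11 (2R,5R)-2-tert-butyl-5-{[(3R)-3-(tert-butyldimethylsilyloxy)-2,2-dimethylchroman-6-yl]methyl}-1,3-dioxolan-4-one; 12 3,4-bis(benzyloxy)benzaldehyde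
Product: 14 (2R,5S)-5-{[3,4-bis(benzyloxy)phenyl](hydroxy)methyl}-2-tert-butyl-5-{[(3R)-3-(tert-butyldimethylsilyloxy)-2,2-dimethylchroman-6-yl]methyl}-1,3-dioxolan-4-one (carbinol epimers), via lithium enolate 13 (not isolated)
Conditions: LiN(i-Pr)2 (LDA), THF, −78 °C; then 12, −78 °C; AcOH quench at −78 °C
Reagents that add atoms: none
Why: In this Seebach self-regeneration-of-stereocentres aldol addition the planar enolate 13 is attacked anti to the tert-butyl group of the (2R) acetal, so the new C–C bond takes the place of the former hydrogen and the quaternary centre (later lactone C5) forms as (5S), the carbinol centre being a mixture that is oxidised away later.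

**Step 9**
Reactants: 14 (2R,5S)-aldol adduct
Product: 15 methyl (2S)-3-[3,4-bis(benzyloxy)phenyl]-2-{[(3R)-3-(tert-butyldimethylsilyloxy)-2,2-dimethylchroman-6-yl]methyl}-2,3-dihydroxypropanoate (C3 epimers)
Conditions: NaOMe (0.3 equiv), MeOH/THF, 0 °C; AcOH quench
Reagents that add atoms: methanol (CO)
Why: Methoxide opens the activated acylal-type lactone by transesterification and the hemiacetal loses pivalaldehyde, while the cold protic medium keeps retro-aldol cleavage slow, so the quaternary centre is unchanged.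

**Step 10**
Reactants: 15 methyl (2S)-dihydroxy ester
Product: 16 methyl (2S)-3-[3,4-bis(benzyloxy)phenyl]-2-{[(3R)-3-(tert-butyldimethylsilyloxy)-2,2-dimethylchroman-6-yl]methyl}-2-hydroxy-3-oxopropanoate
Conditions: IBX, DMSO, rt
Reagents that add atoms: none
Why: IBX oxidation converts the secondary benzylic alcohol into the aryl ketone without cleaving the 1,2-diol and cannot touch the tertiary alcohol.

**Step 11**
Reactants: 16 methyl (2S)-hydroxy keto ester; 17 methoxyacetyl chloride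
Product: 18 methyl (2S)-3-[3,4-bis(benzyloxy)phenyl]-2-{[(3R)-3-(tert-butyldimethylsilyloxy)-2,2-dimethylchroman-6-yl]methyl}-2-(2-methoxyacetoxy)-3-oxopropanoate
Conditions: pyridine, DMAP, CH2Cl2, 0 to 40 °C
Reagents that add atoms: none
Why: DMAP-catalysed acylation with the small, reactive acid chloride esterifies the fairly acidic tertiary α-hydroxy group, which is the only free OH in 16.

**Step 12**
Reactants: 18 methoxyacetate ester
Product: 20 methyl (2S)-3-[3,4-bis(benzyloxy)phenyl]-2-{[(3R)-3-(tert-butyldimethylsilyloxy)-2,2-dimethylchroman-6-yl]methyl}-4-methoxy-5-oxo-2,5-dihydrofuran-2-carboxylate, via β-hydroxy lactone 19 (not isolated)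
Conditions: DBU, CF3CO2i-Pr, MeCN, 65 °C
Reagents that add atoms: none
Why: In this intramolecular aldol condensation the methoxyacetate enolate adds 5-exo to the neighbouring aryl ketone to give 19 and the trifluoroacetate ester drives the dehydration by taking up the water, the quaternary centre not being involved.

**Step 13**
Reactants: 20 silyl-protected butenolide
Product: 21 methyl (2S)-3-[3,4-bis(benzyloxy)phenyl]-2-{[(3R)-3-hydroxy-2,2-dimethylchroman-6-yl]methyl}-4-methoxy-5-oxo-2,5-dihydrofuran-2-carboxylate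
Conditions: HF·pyridine, pyridine, THF, 0 °C to rt
Reagents that add atoms: none
Why: Fluoride-mediated desilylation under buffered, mildly acidic conditions removes the silyl ether without harming the methyl ester, the butenolide or the benzyl ethers.

**Step 14**
Reactants: 21 dibenzyl-protected butenolide
Product: 22 methyl (2S)-3-(3,4-dihydroxyphenyl)-2-{[(3R)-3-hydroxy-2,2-dimethylchroman-6-yl]methyl}-4-methoxy-5-oxo-2,5-dihydrofuran-2-carboxylate (CNP0289675.1)
Conditions: H2 (1 atm), Pd/C (10 %), EtOAc/MeOH, rt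
Reagents that add atoms: none
Why: Hydrogenolysis (O-debenzylation) frees the catechol, while the tetrasubstituted conjugated butenolide alkene and the non-benzylic C–O bonds are not reduced under these mild conditions.

**Compound list**
1 | D-tyrosine | N[C@H](Cc1ccc(O)cc1)C(=O)O | starting material
2 | (S)-3-(4-hydroxybenzyl)oxiran-2-one (α-lactone, not isolated) | O1[C@@H](Cc2ccc(O)cc2)C1=O | intermediate
3 | (R)-2-hydroxy-3-(4-hydroxyphenyl)propanoic acid | O[C@H](Cc1ccc(O)cc1)C(=O)O | intermediate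
4 | (2R,5R)-2-tert-butyl-5-(4-hydroxybenzyl)-1,3-dioxolan-4-one | CC(C)(C)[C@@H]1O[C@H](Cc2ccc(O)cc2)C(=O)O1 | intermediate
5 | 3-chloro-3-methylbut-1-yne | CC(C)(Cl)C#C | starting material
6 | (2R,5R)-2-tert-butyl-5-{4-[(2-methylbut-3-yn-2-yl)oxy]benzyl}-1,3-dioxolan-4-one | CC(C)(C)[C@@H]1O[C@H](Cc2ccc(OC(C)(C)C#C)cc2)C(=O)O1 | intermediate
7 | (2R,5R)-2-tert-butyl-5-[4-hydroxy-3-(3-methylbuta-1,2-dien-1-yl)benzyl]-1,3-dioxolan-4-one (not isolated) | CC(C)(C)[C@@H]1O[C@H](Cc2ccc(O)c(C=C=C(C)C)c2)C(=O)O1 | intermediate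
8 | (2R,5R)-2-tert-butyl-5-[(2,2-dimethyl-2H-chromen-6-yl)methyl]-1,3-dioxolan-4-one | CC(C)(C)[C@@H]1O[C@H](Cc2ccc3c(c2)C=CC(C)(C)O3)C(=O)O1 | intermediate
9 | (2R,5R)-2-tert-butyl-5-{[(3R,4R)-3,4-epoxy-2,2-dimethylchroman-6-yl]methyl}-1,3-dioxolan-4-one | CC(C)(C)[C@@H]1O[C@H](Cc2ccc3c(c2)[C@H]4O[C@H]4C(C)(C)O3)C(=O)O1 | intermediate
10 | (2R,5R)-2-tert-butyl-5-{[(3R)-3-hydroxy-2,2-dimethylchroman-6-yl]methyl}-1,3-dioxolan-4-one | CC(C)(C)[C@@H]1O[C@H](Cc2ccc3c(c2)C[C@@H](O)C(C)(C)O3)C(=O)O1 | intermediate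
11 | (2R,5R)-2-tert-butyl-5-{[(3R)-3-(tert-butyldimethylsilyloxy)-2,2-dimethylchroman-6-yl]methyl}-1,3-dioxolan-4-one | CC(C)(C)[C@@H]1O[C@H](Cc2ccc3c(c2)C[C@@H](O[Si](C)(C)C(C)(C)C)C(C)(C)O3)C(=O)O1 | intermediate
12 | 3,4-bis(benzyloxy)benzaldehyde | O=Cc1ccc(OCc2ccccc2)c(OCc2ccccc2)c1 | starting material
13 | lithium enolate of 11, (2R) acetal centre kept (not isolated) | CC(C)(C)[C@@H]1OC(Cc2ccc3c(c2)C[C@@H](O[Si](C)(C)C(C)(C)C)C(C)(C)O3)=C(O[Li])O1 | intermediate
14 | (2R,5S)-5-{[3,4-bis(benzyloxy)phenyl](hydroxy)methyl}-2-tert-butyl-5-{[(3R)-3-(tert-butyldimethylsilyloxy)-2,2-dimethylchroman-6-yl]methyl}-1,3-dioxolan-4-one, carbinol epimers | CC(C)(C)[C@@H]1O[C@@](Cc2ccc3c(c2)C[C@@H](O[Si](C)(C)C(C)(C)C)C(C)(C)O3)(C(O)c2ccc(OCc3ccccc3)c(OCc3ccccc3)c2)C(=O)O1 | intermediate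
15 | methyl (2S)-3-[3,4-bis(benzyloxy)phenyl]-2-{[(3R)-3-(tert-butyldimethylsilyloxy)-2,2-dimethylchroman-6-yl]methyl}-2,3-dihydroxypropanoate, C3 epimers | COC(=O)[C@](O)(Cc1ccc2c(c1)C[C@@H](O[Si](C)(C)C(C)(C)C)C(C)(C)O2)C(O)c1ccc(OCc2ccccc2)c(OCc2ccccc2)c1 | intermediate
16 | methyl (2S)-3-[3,4-bis(benzyloxy)phenyl]-2-{[(3R)-3-(tert-butyldimethylsilyloxy)-2,2-dimethylchroman-6-yl]methyl}-2-hydroxy-3-oxopropanoate | COC(=O)[C@](O)(Cc1ccc2c(c1)C[C@@H](O[Si](C)(C)C(C)(C)C)C(C)(C)O2)C(=O)c1ccc(OCc2ccccc2)c(OCc2ccccc2)c1 | intermediate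
17 | methoxyacetyl chloride | COCC(=O)Cl | starting material
18 | methyl (2S)-3-[3,4-bis(benzyloxy)phenyl]-2-{[(3R)-3-(tert-butyldimethylsilyloxy)-2,2-dimethylchroman-6-yl]methyl}-2-(2-methoxyacetoxy)-3-oxopropanoate | COC(=O)[C@](OC(=O)COC)(Cc1ccc2c(c1)C[C@@H](O[Si](C)(C)C(C)(C)C)C(C)(C)O2)C(=O)c1ccc(OCc2ccccc2)c(OCc2ccccc2)c1 | intermediate
19 | methyl (2S)-3-[3,4-bis(benzyloxy)phenyl]-2-{[(3R)-3-(tert-butyldimethylsilyloxy)-2,2-dimethylchroman-6-yl]methyl}-3-hydroxy-4-methoxy-5-oxotetrahydrofuran-2-carboxylate, C3/C4 epimers (not isolated) | COC(=O)[C@@]1(Cc2ccc3c(c2)C[C@@H](O[Si](C)(C)C(C)(C)C)C(C)(C)O3)OC(=O)C(OC)C1(O)c1ccc(OCc2ccccc2)c(OCc2ccccc2)c1 | intermediate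
20 | methyl (2S)-3-[3,4-bis(benzyloxy)phenyl]-2-{[(3R)-3-(tert-butyldimethylsilyloxy)-2,2-dimethylchroman-6-yl]methyl}-4-methoxy-5-oxo-2,5-dihydrofuran-2-carboxylate | COC(=O)[C@@]1(Cc2ccc3c(c2)C[C@@H](O[Si](C)(C)C(C)(C)C)C(C)(C)O3)OC(=O)C(OC)=C1c1ccc(OCc2ccccc2)c(OCc2ccccc2)c1 | intermediate
21 | methyl (2S)-3-[3,4-bis(benzyloxy)phenyl]-2-{[(3R)-3-hydroxy-2,2-dimethylchroman-6-yl]methyl}-4-methoxy-5-oxo-2,5-dihydrofuran-2-carboxylate | COC(=O)[C@@]1(Cc2ccc3c(c2)C[C@@H](O)C(C)(C)O3)OC(=O)C(OC)=C1c1ccc(OCc2ccccc2)c(OCc2ccccc2)c1 | intermediate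
22 | methyl (2S)-3-(3,4-dihydroxyphenyl)-2-{[(3R)-3-hydroxy-2,2-dimethylchroman-6-yl]methyl}-4-methoxy-5-oxo-2,5-dihydrofuran-2-carboxylate | COC(=O)[C@@]1(Cc2ccc3c(c2)C[C@@H](O)C(C)(C)O3)OC(=O)C(OC)=C1c1ccc(O)c(O)c1 | target

**Step count and risks**
Total steps: 14. Longest linear sequence: 14 steps (1 to 22); compounds 5, 12 and 17 are bought and enter directly.

Steps most likely to fail:

Step 8 (aldol). The hindered tertiary enolate and the electron-rich aldehyde may give low conversion through retro-aldol reversal. The fallback sets out from 11 and comes back at 16. Commercial 3,4-bis(benzyloxy)benzoic acid is turned with (COCl)2 and catalytic DMF into 3,4-bis(benzyloxy)benzoyl chloride F1. Enolate 13, made from 11 as before, is C-acylated by F1 at −78 °C in an irreversible Claisen-type condensation, again anti to the tert-butyl group, to give (2R,5S)-5-[3,4-bis(benzyloxy)benzoyl]-2-tert-butyl-5-{[(3R)-3-(tert-butyldimethylsilyloxy)-2,2-dimethylchroman-6-yl]methyl}-1,3-dioxolan-4-one F2. Brief NaOMe/MeOH at −20 °C opens the lactone of F2 to 16, so 14 and 15 are bypassed.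

Step 11 (acylation of the tertiary alcohol). The alcohol is flanked by three substituents and may not acylate cleanly. The fallback sets out from 16 and comes back at 19. It makes the C3–C4 bond first: the lithium enolate of methyl methoxyacetate (LiN(i-Pr)2, THF, −78 °C, 2.5 equiv, the first equivalent taking the OH proton) adds to the ketone of 16 to give dimethyl (2S)-3-[3,4-bis(benzyloxy)phenyl]-2-{[(3R)-3-(tert-butyldimethylsilyloxy)-2,2-dimethylchroman-6-yl]methyl}-2,3-dihydroxy-4-methoxypentanedioate F3. On warming, the tertiary C2 alkoxide of F3 lactonises onto the new ester (five-membered ring) to give 19, which the DBU/CF3CO2i-Pr conditions of step 12 dehydrate to 20.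

Step 12 (aldol condensation). The enolate could instead attack the neighbouring methyl ester (Dieckmann-type closure to a tetronic acid), or the electron-rich ketone may react sluggishly. The fallback sets out from 16 and comes back at 20. It uses an intramolecular Horner–Wadsworth–Emmons olefination: 2-(dimethoxyphosphoryl)-2-methoxyacetic acid F4, made by LiOH saponification of commercial methyl 2-(dimethoxyphosphoryl)-2-methoxyacetate, is coupled to 16 with DCC/DMAP to give methyl (2S)-3-[3,4-bis(benzyloxy)phenyl]-2-{[(3R)-3-(tert-butyldimethylsilyloxy)-2,2-dimethylchroman-6-yl]methyl}-2-[2-(dimethoxyphosphoryl)-2-methoxyacetoxy]-3-oxopropanoate F5. LiCl/DBU in MeCN then closes the ring on the ketone; the soft phosphonate carbanion ignores the methyl ester and the olefination is irreversible, so 20 forms directly.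

**Further compounds**
F1 | step 8 | 3,4-bis(benzyloxy)benzoyl chloride | O=C(Cl)c1ccc(OCc2ccccc2)c(OCc2ccccc2)c1
F2 | step 8 | (2R,5S)-5-[3,4-bis(benzyloxy)benzoyl]-2-tert-butyl-5-{[(3R)-3-(tert-butyldimethylsilyloxy)-2,2-dimethylchroman-6-yl]methyl}-1,3-dioxolan-4-one | CC(C)(C)[C@@H]1O[C@@](Cc2ccc3c(c2)C[C@@H](O[Si](C)(C)C(C)(C)C)C(C)(C)O3)(C(=O)c2ccc(OCc3ccccc3)c(OCc3ccccc3)c2)C(=O)O1
F3 | step 11 | dimethyl (2S)-3-[3,4-bis(benzyloxy)phenyl]-2-{[(3R)-3-(tert-butyldimethylsilyloxy)-2,2-dimethylchroman-6-yl]methyl}-2,3-dihydroxy-4-methoxypentanedioate, C3/C4 epimers | COC(=O)[C@](O)(Cc1ccc2c(c1)C[C@@H](O[Si](C)(C)C(C)(C)C)C(C)(C)O2)C(O)(c1ccc(OCc2ccccc2)c(OCc2ccccc2)c1)C(OC)C(=O)OC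
F4 | step 12 | 2-(dimethoxyphosphoryl)-2-methoxyacetic acid | COC(C(=O)O)P(=O)(OC)OC
F5 | step 12 | methyl (2S)-3-[3,4-bis(benzyloxy)phenyl]-2-{[(3R)-3-(tert-butyldimethylsilyloxy)-2,2-dimethylchroman-6-yl]methyl}-2-[2-(dimethoxyphosphoryl)-2-methoxyacetoxy]-3-oxopropanoate | COC(=O)[C@](OC(=O)C(OC)P(=O)(OC)OC)(Cc1ccc2c(c1)C[C@@H](O[Si](C)(C)C(C)(C)C)C(C)(C)O2)C(=O)c1ccc(OCc2ccccc2)c(OCc2ccccc2)c1
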